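The plan rests on cutting the O5–C(CH3)2 bond of the dihydropyran fused to ring A, together with its twin, O4'–C(CH3)2 on ring B. The key step is an acid-catalysed twofold cycloisomerisation of an open 6,8,3'-triprenylcoumaronochromone whose O7 carries an allyl group. One operation closes both dihydropyrans and creates both fully substituted ether carbons. It exploits the oxygen environment of the three prenyl groups. C6 has only O5–H within reach and C3' only O4'–H (O2' is locked in the furan). C8 sits between O1 of ring C and the allylated O7 and stays open. The precursor arises from a symmetric ring A ketene dithioacetal and a prenylated hydroxyquinone.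

Key step: step 8

Remark: isoflavonoid numbering is used (ring A C5–C8, pyranone ring C O1–C4, ring B C1'–C6'). "Coumaronochromone" means 11H-benzofuro[2,3-b]chromen-11-one, with the furan oxygen joining C2 and C2'. The target has no stereocentre and no configurable double bond, so no step has to control configuration.

Step 1
Reactants: 1 2,4,6-trihydroxyacetophenone; 2 prenyl bromide (2.1 equiv)
Product: 3 3,5-diprenyl-2,4,6-trihydroxyacetophenone
Conditions: KOH (2.2 equiv), H2O, 0 °C to rt
Reagents that add atoms: none
Why: Base-mediated C-alkylation of an acylphloroglucinol anion should place one prenyl group on each of the two equivalent nucleophilic ring carbons C3 and C5, and limiting the bromide to two equivalents restrains geminal over-alkylation.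

Step 2
Reactants: 3 3,5-diprenyl-2,4,6-trihydroxyacetophenone
Product: 4 4-O-allyl-3,5-diprenyl-2,6-dihydroxyacetophenone
Conditions: allyl alcohol, PPh3, DIAD, THF, 0 °C to rt
Reagents that add atoms: allyl alcohol, C=CCO
Why: The Mitsunobu etherification should select the most acidic and only non-chelated phenol (para to the acetyl group), avoids the dearomatising C-alkylation possible with allyl halides and base, and installs a group that is inert to strong base and to acid.

Step 3
Reactants: 4 4-O-allyl-3,5-diprenyl-2,6-dihydroxyacetophenone
Product: 6 ring A α-aroyl ketene dithioacetal, via tetralithium ene-1,1-dithiolate 5 (not isolated)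
Conditions: LiN(SiMe3)2 (5 equiv), THF, −78 to −10 °C; CS2, −78 to 0 °C; MeI (2.2 equiv), 0 °C to rt; cold 1 M HCl
Reagents that add atoms: carbon disulfide, S=C=S; iodomethane, CI
Why: Polyanion formation, enolate addition to CS2 and double S-methylation is the standard α-oxoketene dithioacetal synthesis, the soft dithiolate should outrun the chelated lithium phenoxides for MeI, and any material that already closes to the 2-methylsulfanylchromone converges in step 7.

Step 4
Reactants: 7 1,2,4-trimethoxybenzene; 2 prenyl bromide
Product: 9 1,2,4-trimethoxy-3-prenylbenzene, via 2,3,6-trimethoxyphenyllithium 8 (not isolated)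
Conditions: n-BuLi, TMEDA, THF, 0 °C to rt; then 2, −78 °C to rt
Reagents that add atoms: none
Why: Directed ortho-metalation should occur at C3, the position flanked by two methoxy groups, and the aryllithium is then alkylated by the primary allylic bromide in an SN2 reaction.

Step 5
Reactants: 9 1,2,4-trimethoxy-3-prenylbenzene
Product: 10 2-methoxy-3-prenyl-1,4-benzoquinone
Conditions: (NH4)2Ce(NO3)6 (2.5 equiv), MeCN–H2O, 0 °C
Reagents that add atoms: water, O
Why: Oxidative demethylation of a hydroquinone dimethyl ether by tetravalent cerium should convert the para-related methoxy groups at C1 and C4 into the quinone carbonyls (oxygen from water) faster than it touches the prenyl double bond, while the C2 methoxy group remains as a vinylogous ester.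

Step 6
Reactants: 10 2-methoxy-3-prenyl-1,4-benzoquinone
Product: 11 2-hydroxy-3-prenyl-1,4-benzoquinone
Conditions: NaOH (1 M aq), THF, 0 °C, Ar; then 1 M HCl
Reagents that add atoms: sodium hydroxide, [Na+].[OH-]
Why: The methoxyquinone is a vinylogous ester, so hydroxide should replace methoxide by addition–elimination at C2, and the resulting quinonate anion resists further attack until it is acidified.

Step 7
Reactants: 6 ring A α-aroyl ketene dithioacetal; 11 2-hydroxy-3-prenyl-1,4-benzoquinone
Product: 13 7-allyloxy-5,4',5'-trihydroxy-6,8,3'-triprenylcoumaronochromone, via 2-methylsulfanylbenzofuran-3-yl ketone 12 (not isolated)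
Conditions: CuBr2 (10 mol %), BF3·OEt2 (30 mol %), MeCN, rt, Ar; then DBU (4 equiv), 40 °C; 1 M HCl
Reagents that add atoms: none
Why: The Lewis-acid-catalysed formal [3+2] annulation of a ketene dithioacetal with a para-quinone (Michael addition, rearomatisation, O-cyclisation with loss of MeSH) should attack quinone C5, the β-position of the C1 carbonyl that the vinylogous-acid 2-OH does not deactivate, and either of the two equivalent ring A phenoxides then displaces the second MeS group by intramolecular addition–elimination to close the pyranone without any external oxidant.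

Step 8
Reactants: 13 7-allyloxy-5,4',5'-trihydroxy-6,8,3'-triprenylcoumaronochromone
Product: 15 7-O-allyl ether of the target, via ring B monochroman 14 (not isolated)
Conditions: p-TsOH (anhydrous, 30 mol %), toluene, 80 °C, Ar
Reagents that add atoms: none
Why: Protonation of a prenyl double bond at its CH carbon develops the tertiary cation, the neighbouring phenolic oxygen captures it and a proton is released, so the step is a catalytic, fully atom-economic isomerisation of the classical type that turns ortho-prenylphenols into 2,2-dimethylchromans by intramolecular hydroalkoxylation. Both rings close in the formally 6-endo-trig Markovnikov mode, because the 5-exo alternative would require a secondary cation. No stereocentre arises, since each new quaternary carbon bears two methyl groups. The required site selectivity is written into the substrate: the C6 prenyl reaches only O5–H because O7 is allylated, the C3' prenyl reaches only O4'–H because O2' belongs to the furan, and the C8 prenyl lies between O1 of ring C and the allylated O7, so its protonation is reversible and unproductive, as is known for prenylated xanthones in which a prenyl group next to an O-alkyl group survives such cyclisations. The catechol O4'–H should close first (14) and the hydrogen-bonded O5–H more slowly, which is the reason for heating in an anhydrous, non-nucleophilic medium. Reversible addition of the allyl ether oxygen to the C8 cation gives an oxonium ion with no easy exit, which should revert.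

Step 9
Reactants: 15 7-O-allyl ether of the target
Product: 16 target CNP0081329.0
Conditions: Pd(PPh3)4 (5 mol %), morpholine (5 equiv), THF, rt; neutral work-up
Reagents that add atoms: none
Why: In this Tsuji–Trost-type deallylation zerovalent palladium ionises only the allyl aryl ether to a π-allyl complex that morpholine intercepts, while the trisubstituted prenyl alkene, both chromans and the free phenols are untouched and the acid-free medium keeps the liberated O7–H from adding to the C8 prenyl group.

Compound list
1 | 2,4,6-trihydroxyacetophenone | CC(=O)c1c(O)cc(O)cc1O | starting material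
2 | prenyl bromide (1-bromo-3-methylbut-2-ene) | CC(C)=CCBr | starting material
3 | 1-[2,4,6-trihydroxy-3,5-bis(3-methylbut-2-en-1-yl)phenyl]ethan-1-one | CC(=O)c1c(O)c(CC=C(C)C)c(O)c(CC=C(C)C)c1O | intermediate
4 | 1-[2,6-dihydroxy-3,5-bis(3-methylbut-2-en-1-yl)-4-(prop-2-en-1-yloxy)phenyl]ethan-1-one | CC(=O)c1c(O)c(CC=C(C)C)c(OCC=C)c(CC=C(C)C)c1O | intermediate
5 | tetralithium salt of the 2-aroylethene-1,1-dithiolate derived from 4 (both phenols also deprotonated) | [Li+].[Li+].[Li+].[Li+].[S-]C([S-])=CC(=O)c1c([O-])c(CC=C(C)C)c(OCC=C)c(CC=C(C)C)c1[O-] | intermediate
6 | 1-[2,6-dihydroxy-3,5-bis(3-methylbut-2-en-1-yl)-4-(prop-2-en-1-yloxy)phenyl]-3,3-bis(methylsulfanyl)prop-2-en-1-one | CSC(SC)=CC(=O)c1c(O)c(CC=C(C)C)c(OCC=C)c(CC=C(C)C)c1O | intermediate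
7 | 1,2,4-trimethoxybenzene | COc1ccc(OC)c(OC)c1 | starting material
8 | 2,3,6-trimethoxyphenyllithium | [Li]c1c(OC)ccc(OC)c1OC | intermediate
9 | 1,2,4-trimethoxy-3-(3-methylbut-2-en-1-yl)benzene | COc1ccc(OC)c(CC=C(C)C)c1OC | intermediate
10 | 2-methoxy-3-(3-methylbut-2-en-1-yl)cyclohexa-2,5-diene-1,4-dione | COC1=C(CC=C(C)C)C(=O)C=CC1=O | intermediate
11 | 2-hydroxy-3-(3-methylbut-2-en-1-yl)cyclohexa-2,5-diene-1,4-dione | OC1=C(CC=C(C)C)C(=O)C=CC1=O | intermediate
12 | [4-allyloxy-2,6-dihydroxy-3,5-diprenylphenyl][5,6-dihydroxy-2-(methylsulfanyl)-7-prenyl-1-benzofuran-3-yl]methanone | CSc1oc2c(CC=C(C)C)c(O)c(O)cc2c1C(=O)c1c(O)c(CC=C(C)C)c(OCC=C)c(CC=C(C)C)c1O | intermediate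
13 | 7-allyloxy-5,4',5'-trihydroxy-6,8,3'-triprenylcoumaronochromone | CC(C)=CCc1c(OCC=C)c(CC=C(C)C)c(O)c2c(=O)c3c(oc12)oc1c(CC=C(C)C)c(O)c(O)cc13 | intermediate
14 | 7-allyloxy-5,5'-dihydroxy-6,8-diprenylcoumaronochromone with the 2,2-dimethyldihydropyran closed on O4'/C3' | CC(C)=CCc1c(OCC=C)c(CC=C(C)C)c(O)c2c(=O)c3c(oc12)oc1c4c(c(O)cc13)OC(C)(C)CC4 | intermediate
15 | 7-allyloxy-5'-hydroxy-8-prenylcoumaronochromone with 2,2-dimethyldihydropyrans closed on O5/C6 and on O4'/C3' | CC(C)=CCc1c(OCC=C)c2c(c3c(=O)c4c(oc13)oc1c3c(c(O)cc14)OC(C)(C)CC3)OC(C)(C)CC2 | intermediate
16 | CNP0081329.0, 7,5'-dihydroxy-8-prenylcoumaronochromone with 2,2-dimethyldihydropyrans on O5/C6 and on O4'/C3' | CC(C)=CCc1c(O)c2c(c3c(=O)c4c(oc13)oc1c3c(c(O)cc14)OC(C)(C)CC3)OC(C)(C)CC2 | target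

Total step count: 9. Longest linear sequence: 6 (steps 1, 2, 3, 7, 8, 9; the branch through steps 4, 5, 6 is equally long).

Steps most likely to fail

Step 8. Closure at the hydrogen-bonded O5–H may be slow. Long acid exposure could then cause migration or hydration of the C8 double bond, or loss of the allyl group through the transient oxonium ion followed by closure onto O7. The fallback replaces the proton by a selenium electrophile. It sets out from 13, which is treated with N-(phenylselanyl)phthalimide (2.1 equiv) and catalytic camphorsulfonic acid in CH2Cl2 at low temperature. Seleniranium formation is reversible at the C8 prenyl group. At C6 and C3' it becomes irreversible through capture by O5–H and O4'–H at the tertiary carbon. This should give the 7-O-allyl hexacycle bearing a phenylselanyl group on each dihydropyran CH, F1, as a diastereomer mixture whose stereocentres are erased next. Radical deselenation with Bu3SnH and AIBN in toluene at 80 °C returns to the route at 15.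

Step 7. The chelating ortho-hydroxy ketone and the hydroxyquinone may sequester the boron Lewis acid. This would leave a sluggish Michael addition, erosion of the C5 over C6 preference, or redox exchange between adduct and quinone. The fallback raises the nucleophilicity of ring C instead of the electrophilicity of the quinone. It sets out from 6, which is heated with morpholine in THF. Sulfur-to-nitrogen exchange and pyranone closure should give 7-allyloxy-5-hydroxy-2-(morpholin-4-yl)-6,8-diprenylchromone F2, a cyclic tertiary enaminone. A Nenitzescu-type benzofuran annulation of F2 with 11 in acetic acid (C3 attack on the quinone, then displacement of morpholine by O2'–H) comes back to the route at 13.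

Step 6. Hydroxide may add in conjugate fashion to the unsubstituted C5 and C6 positions, and the quinone may degrade by base-induced self-condensation before substitution at C2 is complete. The fallback avoids base and the isolated hydroxyquinone. It sets out from 10, which is warmed with aqueous H2SO4 in acetic acid. Acid hydrolysis of the vinylogous ester and lapachol-type ring closure of the hydroxyquinone formed in situ should give 2,2-dimethylchroman-5,8-dione F3. Under the conditions of step 7, F3 and 6 should pass through the chroman-fused 2-methylsulfanylbenzofuran-3-yl ketone F4. They come back to the route at 14, which is then isolated and enters step 8 with only the ring on O5 left to close.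

Further compounds
F1 | step 8 | 7-O-allyl hexacycle carrying a phenylselanyl group at the CH next to each C(CH3)2 (diastereomer mixture, configuration not controlled) | CC(C)=CCc1c(OCC=C)c2c(c3c(=O)c4c(oc13)oc1c3c(c(O)cc14)OC(C)(C)C([Se]c5ccccc5)C3)OC(C)(C)C([Se]c5ccccc5)C2
F2 | step 7 | 7-allyloxy-5-hydroxy-2-(morpholin-4-yl)-6,8-diprenyl-4H-chromen-4-one | CC(C)=CCc1c(OCC=C)c(CC=C(C)C)c(O)c2c(=O)cc(N3CCOCC3)oc12
F3 | step 6 | 2,2-dimethyl-3,4-dihydro-2H-chromene-5,8-dione | CC1(C)CCC2=C(O1)C(=O)C=CC2=O
F4 | step 6 | [4-allyloxy-2,6-dihydroxy-3,5-diprenylphenyl] ketone of the 5-hydroxy-2-(methylsulfanyl)benzofuran fused to a 2,2-dimethyldihydropyran at O6/C7 | CSc1oc2c3c(c(O)cc2c1C(=O)c1c(O)c(CC=C(C)C)c(OCC=C)c(CC=C(C)C)c1O)OC(C)(C)CC3
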